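## The problem

Target 9, 1-[(2,3,6-tribromo-4,5-dihydroxyphenyl)methyl]pyrrolidin-2-one, is a benzene ring with no ring hydrogen left. Numbering the ring from the benzylic position, C1 carries the CH2 group bound to the lactam nitrogen, C2, C5 and C6 carry bromine, and C3 and C4 carry the two catechol hydroxyls. The five-membered lactam is joined to the arene only through the N–CH2–aryl link and there is no stereocentre, so nothing has to be controlled in space; the whole difficulty is placing six substituents on one ring. The free catechol is the fragile part: as its anion it is oxidised by air to the ortho-quinone, so it must stay masked until the last step. The three C–Br bonds exclude reducing metals, organolithium reagents and hydrogenation, while the lactam tolerates Lewis acids and mild base but not prolonged hot aqueous acid or alkali. The feature that opens a short route is that exchanging the oxygens at C3 and C4 for bromine turns the arene into a pentabromobenzyl group, which is symmetric about the C1–C4 axis and purchasable. The two oxygens sit on neighbouring carbons, one of them (C4) para to the benzylic carbon, so a two-carbon diol can deliver both and can only bridge an ortho pair. The synthesis therefore reduces to replacing two particular adjacent bromines out of five by oxygen.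

## Retrosynthesis

**Disconnection 1, unmasking the catechol (9 from 7).** In the retrosynthetic sense the two hydroxyls of 9 are tied together by an ethylene bridge, giving the benzodioxine 7, 1-[(5,7,8-tribromo-2,3-dihydro-1,4-benzodioxin-6-yl)methyl]pyrrolidin-2-one. A free catechol could not be carried through a basic substitution step, and two separate O-alkyl groups would protect it but would not help to place the oxygens. The bridge protects and, one step earlier, is the tether that places them. Precursor 7 is no smaller than 9, but it is stable to air and base. The forward reaction must split two primary alkyl aryl ether bonds with a boron Lewis acid, through the cyclic aryl borate 8, without touching the lactam, the benzylic C–N bond or the three C–Br bonds.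

**Disconnection 2, the key cut (7 from 4 and 5).** Both aryl C–O bonds, C3–O and C4–O, are cut. This opens the dioxane ring and returns the pentabromide 4, 1-[(2,3,4,5,6-pentabromophenyl)methyl]pyrrolidin-2-one, and ethane-1,2-diol 5. Cutting the three C–Br bonds instead leads to electrophilic bromination of a benzodioxine made from a catechol, which is sound but longer and is kept as the fallback. Cutting ring C–C bonds means building the benzene from acyclic pieces and then decorating it, as in the alternatives below. The C–O cut removes a ring and both heteroatom substituents at once and leaves a precursor whose five ring substituents are identical. The forward reaction must replace bromide by alkoxide twice on a ring activated only by its halogens, through the half-way ether 6. Entry must avoid C2 and C6, and closure must go onto C4 rather than C2 (or, from C4, onto either equivalent neighbour).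

**Disconnection 3, the benzylic C–N bond (4 from 1 and 2).** Cutting N–CH2 gives pyrrolidin-2-one 1, used as its sodium salt 3, and pentabromobenzyl bromide 2. Cutting the amide bond instead would build the lactam on a benzylamine in two operations and is held in reserve. The alkylation has to precede the key step, because the benzylic bromide of 2 would be the first site an alkoxide attacks. Once it is the lactam, the benzylic group is a non-leaving, bulky, weakly donating substituent that helps to steer the ring substitution. The forward reaction asks for SN2 at a benzylic carbon flanked by two ortho bromines, at nitrogen and not oxygen of the lactam anion, with no attack on the ring.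

## Roads not taken

**Alternative 1: formal (3+3) cyclocondensation.**
- Cut: ring bonds C1–C2 and C4–C5.
- Forward key step: a strong Lewis acid joins the bis(silyl) dienol ether A1, 1,4-dimethoxy-1,3-bis(trimethylsilyloxy)buta-1,3-diene, with the alkoxy enone A2, (E)-4-methoxy-1-(2-oxopyrrolidin-1-yl)but-3-en-2-one. The methoxy-bearing terminus of A1 adds to the β-carbon of A2, the central carbon of A1 condenses with the ketone, and aromatisation gives the salicylate A3, methyl 2-hydroxy-3-methoxy-6-[(2-oxopyrrolidin-1-yl)methyl]benzoate.
- Merits: the positions of both oxygens and of the side chain follow from connectivity, and no halogen has to be told apart from another.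
- Weak points: A3 is far from 9. It has an ester where C2 needs bromine and hydrogens at C5 and C6, so hydrolysis, bromodecarboxylation, two ring brominations and ether cleavage would follow. The ester carbon is built only to be excised. Neither A1 nor A2 is purchasable, and the lactam and ketone of A2 can chelate the Lewis acid.
- Comparison: in certainty of the oxygen pattern this road is better than the chosen plan. The chosen plan sets against it that all three bromines and the benzylic carbon are bought in place, so 9 is three steps from commercial materials instead of roughly three times as many.

**Alternative 2: oxalate and adipate double Claisen condensation.**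
- Cut: ring bonds C2–C3 and C4–C5.
- Forward key step: an alkoxide base condenses the racemic adipate A4, diethyl 3-[(2-oxopyrrolidin-1-yl)methyl]hexanedioate, twice with diethyl oxalate A5. The six-membered carbocycle closes as the bis-enol A6, diethyl 2,3-dihydroxy-5-[(2-oxopyrrolidin-1-yl)methyl]cyclohexa-1,3-diene-1,4-dicarboxylate.
- Merits: classical, cheap condensation chemistry. The two oxygens come from one oxalate unit and are necessarily adjacent, and both α-carbons of A4 must react, so there is no regiochemical question.
- Weak points: A4 needs a multistep preparation. A6 is not aromatic and must be dehydrogenated. Both ester groups, at C2 and C5, must be exchanged for bromine and C6 brominated. A stereocentre is created only to be destroyed.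
- Comparison: each step of this road has close precedent, which the key step of the chosen plan lacks. The chosen plan sets against it its brevity and a fallback made only of known reactions.

**Alternative 3: thiophene dioxide and bromoalkyne Diels–Alder reaction.**
- Cut: ring bonds C1–C2 and C5–C6.
- Forward key step: the diene A7, 2,5-dibromo-3,4-dimethoxythiophene 1,1-dioxide, adds across the triple bond of A8, 1-(3-bromoprop-2-yn-1-yl)pyrrolidin-2-one. The bridged adduct extrudes its sulfonyl bridge and gives A9, 1-[(2,3,6-tribromo-4,5-dimethoxyphenyl)methyl]pyrrolidin-2-one.
- Merits: convergent; the symmetric diene removes any regiochemical question, and all six substituents arrive in one step. A9 is the bis(methyl ether) of 9, and methyl ethers are cleaved more easily than the ethylene bridge of 7, so its endgame is better than that of the chosen plan.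
- Weak points: oxidising an electron-rich dimethoxythiophene to its dioxide is delicate, and such dioxides tend to dimerise. A7 is a hindered, fully substituted, electron-poor diene that is poorly matched to a haloalkyne of modest reactivity, and the temperatures needed would strain the bromoalkyne.
- Comparison: this road is better in regiochemical certainty and in the final deprotection. The chosen plan sets against it step economy (three linear steps instead of about six over two branches) and purchasable starting materials.

Key step: step 2

Assumption: pentabromobenzyl bromide 2 is taken as purchasable (an intermediate of brominated flame-retardant manufacture); the target is achiral, so no compound of the route needs a stereodescriptor.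

## Route

Step 1
Reactants: 1 pyrrolidin-2-one; 2 1,2,3,4,5-pentabromo-6-(bromomethyl)benzene (pentabromobenzyl bromide)
Product: 4 1-[(2,3,4,5,6-pentabromophenyl)methyl]pyrrolidin-2-one, via sodium 2-oxopyrrolidin-1-ide 3 (not isolated)
Conditions: 1 (1.3 equiv), NaH (1.2 equiv), THF, 0 °C to rt; then 2 (1.0 equiv), THF/DMF, rt to 50 °C
Reagents that add atoms: none
Why: N-alkylation of a lactam anion by SN2: the sodium amidate 3 attacks the benzylic carbon of 2, whose C–Br bond is far more reactive than the aryl C–Br bonds, and soft benzylic halides alkylate lactam anions at nitrogen. Keeping 1 in slight excess over NaH leaves no free hydride to attack the polybromoarene.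

Step 2
Reactants: 4 1-[(2,3,4,5,6-pentabromophenyl)methyl]pyrrolidin-2-one; 5 ethane-1,2-diol
Product: 7 1-[(5,7,8-tribromo-2,3-dihydro-1,4-benzodioxin-6-yl)methyl]pyrrolidin-2-one, via 1-{[2,3,5,6-tetrabromo-4-(2-hydroxyethoxy)phenyl]methyl}pyrrolidin-2-one 6 (not isolated)
Conditions: 5 (3 equiv), Cs2CO3 (3 equiv), degassed DMSO, 100 °C, argon
Reagents that add atoms: none
Why: Proposed new method: the glycol monoalkoxide formed by Cs2CO3 in DMSO adds to a bromine-bearing ring carbon of 4 to give a Meisenheimer anion stabilised inductively by the remaining bromines, bromide leaves, and the pendant alkoxide of 6 repeats the addition–elimination at the neighbouring carbon (tethered double SNAr). The closest known reaction type is the double SNAr of hexafluorobenzene or of activated ortho-dihaloarenes with 1,2-diols or catechols to benzo-fused 1,4-dioxanes and dioxins, together with alkoxide or hydroxide substitution of hexahalobenzenes; a perbrominated benzyl arene with a glycol has no direct precedent. The one new ring, the 1,4-dioxane, closes by attack of the tethered alkoxide on the adjacent sp2 carbon, a six-membered closure that is formally 6-exo-trig with respect to the ring π bond that takes up the charge, and no stereocentre is formed. The step needs site selectivity: entry must avoid C2 and C6, and closure must avoid C2. Entry at C4 should lead, because C4 alone has two ortho and two meta bromines and places the bulky, weakly donating CH2N group para, the pattern that sends nucleophiles para to the alkyl group in alkylpentafluorobenzenes; from C4 both neighbours are equivalent, so closure is unambiguous. Entry at C3 would still converge if closure prefers C4 (ortho bromine, para CH2N) over C2 (ortho CH2N, sterically screened), whereas entry at C2 or C6 gives up one ortho bromine and meets the benzylic substituent. A hard oxygen nucleophile, a carbonate base in place of a carbanion or tert-butoxide, and exclusion of air are chosen to hold back halophilic debromination, and the two new donor oxygens switch off further substitution.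

Step 3
Reactants: 7 1-[(5,7,8-tribromo-2,3-dihydro-1,4-benzodioxin-6-yl)methyl]pyrrolidin-2-one
Product: 9 1-[(2,3,6-tribromo-4,5-dihydroxyphenyl)methyl]pyrrolidin-2-one, via 1-[(2,4,6,7-tetrabromo-1,3,2-benzodioxaborol-5-yl)methyl]pyrrolidin-2-one 8 (not isolated)
Conditions: BBr3 (5 equiv), CH2Cl2, −78 °C to rt, then 40 °C; H2O, 0 °C, work-up under argon
Reagents that add atoms: none
Why: Lewis-acid dealkylation of aryl alkyl ethers with BBr3: coordination at each ether oxygen and SN2 attack of bromide at the adjacent CH2 release the bridge as 1,2-dibromoethane and leave the aryl borate 8, which water hydrolyses to the catechol. The lactam only binds the Lewis acid reversibly (hence the excess), and the benzylic C–N and aryl C–Br bonds are inert to it.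

## Compound list

1 | pyrrolidin-2-one | O=C1CCCN1 | starting material
2 | 1,2,3,4,5-pentabromo-6-(bromomethyl)benzene | BrCc1c(Br)c(Br)c(Br)c(Br)c1Br | starting material
3 | sodium 2-oxopyrrolidin-1-ide | [Na+].O=C1CCC[N-]1 | intermediate
4 | 1-[(2,3,4,5,6-pentabromophenyl)methyl]pyrrolidin-2-one | O=C1CCCN1Cc1c(Br)c(Br)c(Br)c(Br)c1Br | intermediate
5 | ethane-1,2-diol | OCCO | starting material
6 | 1-{[2,3,5,6-tetrabromo-4-(2-hydroxyethoxy)phenyl]methyl}pyrrolidin-2-one | O=C1CCCN1Cc1c(Br)c(Br)c(OCCO)c(Br)c1Br | intermediate
7 | 1-[(5,7,8-tribromo-2,3-dihydro-1,4-benzodioxin-6-yl)methyl]pyrrolidin-2-one | O=C1CCCN1Cc1c(Br)c2OCCOc2c(Br)c1Br | intermediate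
8 | 1-[(2,4,6,7-tetrabromo-1,3,2-benzodioxaborol-5-yl)methyl]pyrrolidin-2-one | O=C1CCCN1Cc1c(Br)c2OB(Br)Oc2c(Br)c1Br | intermediate
9 | 1-[(2,3,6-tribromo-4,5-dihydroxyphenyl)methyl]pyrrolidin-2-one | O=C1CCCN1Cc1c(Br)c(O)c(O)c(Br)c1Br | target

## Step count and risks

Total step count: 3. Longest linear sequence: 3 steps (2 to 4 to 7 to 9).

**Step 2 (key step, proposed new method).**
- What may go wrong: loss of site selectivity in the first substitution (entry at C2 or C6, possibly helped by cation delivery from the lactam carbonyl) or in the ring closure (onto C2); halophilic attack of the alkoxide on bromine with hydrodebromination; or too little electrophilicity of a ring activated only inductively, so that intermolecular bridging of two arenes by one diol competes.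
- Fallback (known chemistry only): it sets out from pyrrolidin-2-one 1 and comes back to the route at 7. The oxygens are put in place before the bromines. Commercial 4-methylbenzene-1,2-diol is bridged with 1,2-dibromoethane (K2CO3, DMF, 90 °C; double Williamson etherification) to 6-methyl-2,3-dihydro-1,4-benzodioxine F1. Its three free ring positions, each ortho or para to an ether oxygen, are brominated exhaustively (excess Br2, FeBr3 cat., CH2Cl2) to 5,7,8-tribromo-6-methyl-2,3-dihydro-1,4-benzodioxine F2. Radical benzylic bromination (NBS, AIBN, PhCF3, reflux) gives 5,7,8-tribromo-6-(bromomethyl)-2,3-dihydro-1,4-benzodioxine F3. The sodium salt 3, made from 1 as in step 1, is then alkylated with F3 to give 7. Regiochemistry is fixed by filling every open position, at the price of three more steps.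

**Step 3.**
- What may go wrong: arrest of the cleavage after the first C–O scission, because the second ether oxygen sits on a borylated, electron-poor ring and is a weak Lewis base; sequestration of the Lewis acid by the lactam carbonyl; and air oxidation of the catechol during work-up.
- Fallback: it sets out from 7 and comes back at 9, replacing the second Lewis-acid cleavage by a redox fragmentation. A limited charge of BBr3 at low temperature (1.2 equiv, CH2Cl2, −78 to 0 °C, then water) is used to stop at the half-opened ether. This is 1-{[2,3,6-tribromo-4-(2-bromoethoxy)-5-hydroxyphenyl]methyl}pyrrolidin-2-one F4 or its isomer 1-{[2,3,6-tribromo-5-(2-bromoethoxy)-4-hydroxyphenyl]methyl}pyrrolidin-2-one F5; either serves. The 2-bromoethyl group is then removed by reductive β-elimination (Zn dust, NaI cat., THF/AcOH, rt to 50 °C; Boord-type fragmentation releasing ethene) to give 9. The acidic medium keeps the phenol protonated, so it cannot re-close onto the bromoethyl group.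

**Step 1.**
- What may go wrong: competition between benzylic SN2 and attack of the lactam anion on the ring (substitution or electron-transfer debromination); O-alkylation to the lactim ether; and slow reaction at a benzylic carbon screened by two ortho bromines, made worse by the poor solubility of 2.
- Fallback: it sets out from 2 and comes back at 4, forming the C–N bond with a neutral amine and closing the lactam afterwards. Compound 2 is treated with commercial methyl 4-aminobutanoate hydrochloride (K2CO3, MeCN, 60 °C) to give methyl 4-{[(2,3,4,5,6-pentabromophenyl)methyl]amino}butanoate F6. Heating F6 (toluene, 110 °C, AcOH cat.) closes the five-membered lactam with loss of methanol and gives 4. The hindered benzyl group should hold back double alkylation.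

## Further compounds

F1 | step 2 | 6-methyl-2,3-dihydro-1,4-benzodioxine | Cc1ccc2OCCOc2c1
F2 | step 2 | 5,7,8-tribromo-6-methyl-2,3-dihydro-1,4-benzodioxine | Cc1c(Br)c2OCCOc2c(Br)c1Br
F3 | step 2 | 5,7,8-tribromo-6-(bromomethyl)-2,3-dihydro-1,4-benzodioxine | BrCc1c(Br)c2OCCOc2c(Br)c1Br
F4 | step 3 | 1-{[2,3,6-tribromo-4-(2-bromoethoxy)-5-hydroxyphenyl]methyl}pyrrolidin-2-one | O=C1CCCN1Cc1c(Br)c(O)c(OCCBr)c(Br)c1Br
F5 | step 3 | 1-{[2,3,6-tribromo-5-(2-bromoethoxy)-4-hydroxyphenyl]methyl}pyrrolidin-2-one | O=C1CCCN1Cc1c(Br)c(OCCBr)c(O)c(Br)c1Br
F6 | step 1 | methyl 4-{[(2,3,4,5,6-pentabromophenyl)methyl]amino}butanoate | COC(=O)CCCNCc1c(Br)c(Br)c(Br)c(Br)c1Br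
A1 | alternative 1 | 1,4-dimethoxy-1,3-bis(trimethylsilyloxy)buta-1,3-diene (double-bond geometry not fixed) | COC=C(O[Si](C)(C)C)C=C(OC)O[Si](C)(C)C
A2 | alternative 1 | (E)-4-methoxy-1-(2-oxopyrrolidin-1-yl)but-3-en-2-one | CO/C=C/C(=O)CN1CCCC1=O
A3 | alternative 1 | methyl 2-hydroxy-3-methoxy-6-[(2-oxopyrrolidin-1-yl)methyl]benzoate | COC(=O)c1c(O)c(OC)ccc1CN1CCCC1=O
A4 | alternative 2 | diethyl 3-[(2-oxopyrrolidin-1-yl)methyl]hexanedioate (racemic) | CCOC(=O)CC(CN1CCCC1=O)CCC(=O)OCC
A5 | alternative 2 | diethyl oxalate | CCOC(=O)C(=O)OCC
A6 | alternative 2 | diethyl 2,3-dihydroxy-5-[(2-oxopyrrolidin-1-yl)methyl]cyclohexa-1,3-diene-1,4-dicarboxylate (racemic) | CCOC(=O)C1=C(O)C(O)=C(C(=O)OCC)C(CN2CCCC2=O)C1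
A7 | alternative 3 | 2,5-dibromo-3,4-dimethoxythiophene 1,1-dioxide | COC1=C(Br)S(=O)(=O)C(Br)=C1OC
A8 | alternative 3 | 1-(3-bromoprop-2-yn-1-yl)pyrrolidin-2-one | O=C1CCCN1CC#CBr
A9 | alternative 3 | 1-[(2,3,6-tribromo-4,5-dimethoxyphenyl)methyl]pyrrolidin-2-one | O=C1CCCN1Cc1c(Br)c(OC)c(OC)c(Br)c1Br
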